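**Plan**

- Retrosynthesis: the seven hydroxyls are first traced back to ethers. Ring A (C1 = the carbon carrying the ether oxygen to ring B) is then cut at C1–C2, C3–C4 and C5–C6 into an aryloxyketene (C1, C6) and two ethoxyacetylenes (C2/C3 and C4/C5).
- Enabling feature: in ring A the ether carbon C1 lies between two C–OH carbons, the third C–OH is para to it, and C3/C5 are C–H. This is the oxygen/hydrogen alternation that a C=C=O unit and two head-to-tail ynol ethers leave behind.
- Further cuts: the O–CH2 bond of the aryloxyacetyl unit (phenol alkylation), the C–O bond of that phenol (Baeyer–Villiger on an aldehyde), and the B–C diaryl ether bond (Chan–Lam coupling of syringaldehyde with a boronic acid made by C–H borylation).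
- Forward order: rings C and B come from bought arenes and are joined through oxygen (step 2), the two-carbon ketene precursor is attached (steps 3–5), ring A is closed (step 6), and all ethers are cleaved (step 7).
- Stereochemistry: the target is achiral and has no stereocentre; the sp3 centres passed through in step 6 vanish on aromatisation.

Key step: step 6

**Route**

Step 1
Reactants: 1 2-bromo-1,3-dimethoxybenzene
Product: 3 (4-bromo-3,5-dimethoxyphenyl)boronic acid, via pinacol boronate 2 (not isolated)
Conditions: [Ir(OMe)(cod)]2 (1 mol %), 4,4'-di-tert-butyl-2,2'-bipyridine (2 mol %), B2pin2 (0.6 equiv), THF, 80 °C; then NaIO4, THF/H2O, rt, then 1 M HCl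
Reagents that add atoms: bis(pinacolato)diboron, CC1(C)OB(OC1(C)C)B1OC(C)(C)C(C)(C)O1; water, O
Why: Iridium-catalysed C–H borylation is sterically controlled and should functionalise only C5 of 1, the single C–H with no ortho substituent, leaving the C–Br bond untouched; periodate cleavage of the pinacol ester in the same flask is a standard way to the free boronic acid.

Step 2
Reactants: 3 (4-bromo-3,5-dimethoxyphenyl)boronic acid; 4 syringaldehyde (4-hydroxy-3,5-dimethoxybenzaldehyde)
Product: 5 4-(4-bromo-3,5-dimethoxyphenoxy)-3,5-dimethoxybenzaldehyde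
Conditions: 3 (2 equiv), Cu(OAc)2 (2 equiv), pyridine (5 equiv), 4 Å MS, CH2Cl2, air, rt
Reagents that add atoms: none
Why: Chan–Lam–Evans O-arylation with an unhindered arylboronic acid is known to tolerate doubly ortho-substituted phenols, and the aldehyde and the aryl bromide are inert to Cu(OAc)2 at room temperature.

Step 3
Reactants: 5 4-(4-bromo-3,5-dimethoxyphenoxy)-3,5-dimethoxybenzaldehyde
Product: 7 4-(4-bromo-3,5-dimethoxyphenoxy)-3,5-dimethoxyphenol, via aryl formate 6 (not isolated)
Conditions: mCPBA (1.5 equiv), CH2Cl2, 0 °C to rt; after NaHCO3 wash, K2CO3 (cat.), MeOH, rt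
Reagents that add atoms: mCPBA (3-chloroperoxybenzoic acid), OOC(=O)c1cccc(Cl)c1
Why: Baeyer–Villiger (Dakin-type) oxidation, in which the electron-rich aryl group with its para aryloxy substituent migrates in preference to hydrogen, as with 3,4,5-trimethoxybenzaldehyde, and the labile formate 6 is then cleaved by methanolysis.

Step 4
Reactants: 7 4-(4-bromo-3,5-dimethoxyphenoxy)-3,5-dimethoxyphenol; 8 ethyl bromoacetate
Product: 10 2-[4-(4-bromo-3,5-dimethoxyphenoxy)-3,5-dimethoxyphenoxy]acetic acid, via ethyl ester 9 (not isolated)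
Conditions: 8 (1.2 equiv), K2CO3, DMF, rt; then LiOH, H2O, rt; 1 M HCl work-up
Reagents that add atoms: lithium hydroxide, [Li+].[OH-]
Why: Williamson alkylation of an unhindered phenoxide (both ortho positions are C–H) with a reactive α-bromo ester, followed by saponification in the same flask; the diaryl ethers, methyl ethers and aryl bromide are stable to both stages.

Step 5
Reactants: 10 2-[4-(4-bromo-3,5-dimethoxyphenoxy)-3,5-dimethoxyphenoxy]acetic acid
Product: 11 2-[4-(4-bromo-3,5-dimethoxyphenoxy)-3,5-dimethoxyphenoxy]acetyl chloride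
Conditions: 1-chloro-N,N,2-trimethylprop-1-en-1-amine (1.05 equiv), CH2Cl2, 0 °C to rt; used crude
Reagents that add atoms: 1-chloro-N,N,2-trimethylprop-1-en-1-amine, CC(C)=C(Cl)N(C)C
Why: Acid chloride formation with an α-chloroenamine (Ghosez reagent) runs under neutral conditions and produces neither HCl nor a Vilsmeier- or oxalyl-type electrophile that could attack the very electron-rich rings B and C.

Step 6
Reactants: 11 2-[4-(4-bromo-3,5-dimethoxyphenoxy)-3,5-dimethoxyphenoxy]acetyl chloride; 12 ethoxyacetylene (two molecules)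
Product: 19 2-[4-(4-bromo-3,5-dimethoxyphenoxy)-3,5-dimethoxyphenoxy]-3,5-diethoxyphenol, via aryloxyketene 13 (not isolated), via 4-aryloxy-3-ethoxycyclobutenone 14 (not isolated), via vinylketene 15 (not isolated), via 4-vinylcyclobutenone 16 (not isolated), via dienylketene 17 (not isolated), via cyclohexadienone 18 (not isolated)
Conditions: 12 (6 equiv), Et3N (1.2 equiv, slow addition), toluene, 0 °C to rt; filtration from Et3NHCl under argon; then 85 °C, sealed tube
Reagents that add atoms: none
Why: Proposed new method: Et3N dehydrochlorinates 11 to aryloxyketene 13, whose electrophilic carbonyl carbon is attacked by the unsubstituted carbon of 12 in a (2+2) cycloaddition to cyclobutenone 14; on heating, conrotatory four-electron opening of 14 (aryloxy group outward) gives vinylketene 15, which takes up a second molecule of 12 in the same sense to give 16, and reversible opening of 16 delivers dienylketene 17 for a six-electron electrocyclisation to cyclohexadienone 18, which enolises to phenol 19. The closest known reaction types are the (2+2) cycloaddition of ketenes generated from acid chlorides with ethoxyacetylene and the Danheiser benzannulation of cyclobutenones with alkoxyalkynes; not yet shown are a cyclobutenone with an aryloxy group on its sp3 carbon and the running of both stages in one flask with a single alkyne. Ring A, the only ring formed, closes by 6π electrocyclisation of 17, which re-forms the bond between the two former ketene carbons; the three new ring bonds (C1–C2 from the first cycloaddition, C3–C4 and C5–C6 from the second) are in place by then. No stereocentre is created in 19, since the sp3 carbons of 14, 16 and 18 are racemic and disappear on aromatisation. The step needs head-to-tail uptake of both alkynes, which the polarisation of the ynol ether (nucleophilic β-carbon) against the ketene carbonyl carbon secures, so that one ethoxy group ends next to the aryloxy carbon and the other para to it; a direct (4+2) addition of 12 to 15 would give the 4-aryloxy-3,5-diethoxyphenol isomer, which step 7 converts into the same target. The oxygen donor on the sp3 carbon of 14 should lower the ring-opening barrier enough for the cascade to run at 85 °C, below the temperature at which 12 loses ethylene.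

Step 7
Reactants: 19 2-[4-(4-bromo-3,5-dimethoxyphenoxy)-3,5-dimethoxyphenoxy]-3,5-diethoxyphenol
Product: 20 2-[4-(4-bromo-3,5-dihydroxyphenoxy)-3,5-dihydroxyphenoxy]benzene-1,3,5-triol (CNP0170882.0)
Conditions: BBr3 (12 equiv), CH2Cl2, −78 °C to rt; then H2O, 0 °C; work-up under argon
Reagents that add atoms: none
Why: BBr3-mediated cleavage of aryl alkyl ethers (bromide attacks the O-alkyl carbon of the boron-complexed ether) should remove the four methyl and two ethyl groups, while the diaryl ether C–O bonds and the aryl C–Br bond, which offer no SN2-reactive carbon, stay intact.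

**Compound list**

ArO = 4-(4-bromo-3,5-dimethoxyphenoxy)-3,5-dimethoxyphenoxy

1 | 2-bromo-1,3-dimethoxybenzene | COc1cccc(OC)c1Br | starting material
2 | 2-(4-bromo-3,5-dimethoxyphenyl)-4,4,5,5-tetramethyl-1,3,2-dioxaborolane | COc1cc(B2OC(C)(C)C(C)(C)O2)cc(OC)c1Br | intermediate
3 | (4-bromo-3,5-dimethoxyphenyl)boronic acid | COc1cc(B(O)O)cc(OC)c1Br | intermediate
4 | syringaldehyde (4-hydroxy-3,5-dimethoxybenzaldehyde) | COc1cc(C=O)cc(OC)c1O | starting material
5 | 4-(4-bromo-3,5-dimethoxyphenoxy)-3,5-dimethoxybenzaldehyde | COc1cc(C=O)cc(OC)c1Oc1cc(OC)c(Br)c(OC)c1 | intermediate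
6 | 4-(4-bromo-3,5-dimethoxyphenoxy)-3,5-dimethoxyphenyl formate | COc1cc(OC=O)cc(OC)c1Oc1cc(OC)c(Br)c(OC)c1 | intermediate
7 | 4-(4-bromo-3,5-dimethoxyphenoxy)-3,5-dimethoxyphenol | COc1cc(O)cc(OC)c1Oc1cc(OC)c(Br)c(OC)c1 | intermediate
8 | ethyl bromoacetate | CCOC(=O)CBr | starting material
9 | ethyl 2-[4-(4-bromo-3,5-dimethoxyphenoxy)-3,5-dimethoxyphenoxy]acetate | CCOC(=O)COc1cc(OC)c(Oc2cc(OC)c(Br)c(OC)c2)c(OC)c1 | intermediate
10 | 2-[4-(4-bromo-3,5-dimethoxyphenoxy)-3,5-dimethoxyphenoxy]acetic acid | OC(=O)COc1cc(OC)c(Oc2cc(OC)c(Br)c(OC)c2)c(OC)c1 | intermediate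
11 | 2-[4-(4-bromo-3,5-dimethoxyphenoxy)-3,5-dimethoxyphenoxy]acetyl chloride | COc1cc(OCC(=O)Cl)cc(OC)c1Oc1cc(OC)c(Br)c(OC)c1 | intermediate
12 | ethoxyacetylene (ethoxyethyne) | CCOC#C | starting material
13 | 2-(ArO)ethen-1-one (aryloxyketene) | O=C=COc1cc(OC)c(Oc2cc(OC)c(Br)c(OC)c2)c(OC)c1 | intermediate
14 | racemic 4-(ArO)-3-ethoxycyclobut-2-en-1-one | CCOC1=CC(=O)C1Oc1cc(OC)c(Oc2cc(OC)c(Br)c(OC)c2)c(OC)c1 | intermediate
15 | (3Z)-4-(ArO)-3-ethoxybuta-1,3-dien-1-one (vinylketene) | O=C=C/C(OCC)=C/Oc1cc(OC)c(Oc2cc(OC)c(Br)c(OC)c2)c(OC)c1 | intermediate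
16 | racemic 4-[(Z)-2-(ArO)-1-ethoxyethenyl]-3-ethoxycyclobut-2-en-1-one | CCOC1=CC(=O)C1/C(OCC)=C/Oc1cc(OC)c(Oc2cc(OC)c(Br)c(OC)c2)c(OC)c1 | intermediate
17 | (3E,5Z)-6-(ArO)-3,5-diethoxyhexa-1,3,5-trien-1-one (dienylketene) | O=C=C/C(OCC)=C\C(OCC)=C\Oc1cc(OC)c(Oc2cc(OC)c(Br)c(OC)c2)c(OC)c1 | intermediate
18 | racemic 6-(ArO)-3,5-diethoxycyclohexa-2,4-dien-1-one | CCOC1=CC(=O)C(Oc2cc(OC)c(Oc3cc(OC)c(Br)c(OC)c3)c(OC)c2)C(OCC)=C1 | intermediate
19 | 2-[4-(4-bromo-3,5-dimethoxyphenoxy)-3,5-dimethoxyphenoxy]-3,5-diethoxyphenol | CCOc1cc(O)c(Oc2cc(OC)c(Oc3cc(OC)c(Br)c(OC)c3)c(OC)c2)c(OCC)c1 | intermediate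
20 | 2-[4-(4-bromo-3,5-dihydroxyphenoxy)-3,5-dihydroxyphenoxy]benzene-1,3,5-triol | Oc1cc(O)c(Oc2cc(O)c(Oc3cc(O)c(Br)c(O)c3)c(O)c2)c(O)c1 | target

**Step count and risks**

Total steps: 7. Longest linear sequence: 7 steps (from 1 to 20).

Steps most likely to fail:

1. Step 6 (the proposed new method). The aryloxyketene may dimerise or oligomerise before the alkyne intercepts it. Cyclobutenone 14 may not open at a temperature that ethoxyacetylene survives. The phenol formed may be acylated by vinylketene still present; a brief K2CO3/MeOH treatment of the crude product would reverse that. Fallback by known chemistry, setting out from phenol 7: a copper-catalysed Ullmann-type ether synthesis with commercial 2-iodo-1,3,5-trimethoxybenzene (CuI, picolinic acid, K3PO4, DMSO, 90 °C) should give 2-[4-(4-bromo-3,5-dimethoxyphenoxy)-3,5-dimethoxyphenoxy]-1,3,5-trimethoxybenzene F1. The iodide, used in excess, should react ahead of the less reactive C–Br bond of ring C. Cleavage of all seven methyl ethers with BBr3 under the conditions of step 7 then rejoins the route at target 20.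

2. Step 2. C–O bond formation at the doubly ortho-substituted, formyl-deactivated phenoxide may be slow, so that the boronic acid is lost to protodeboronation, homocoupling and oxidation. Fallback, setting out from boronic acid 3: copper-mediated iododeboronation (KI, CuI, 1,10-phenanthroline, MeOH/H2O, air, 80 °C) should give 2-bromo-5-iodo-1,3-dimethoxybenzene F2. Ullmann-type coupling of F2 with syringaldehyde 4 (CuI, picolinic acid, K3PO4, DMSO, 90 °C), selective for the unhindered C–I bond over the doubly flanked C–Br bond, returns to the route at aldehyde 5.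

3. Step 7. The two ethyl ethers may be cleaved more slowly than the methyl ethers, leaving partly alkylated material, and the free heptaphenol may be oxidised by air or lost on silica during purification. Fallback, setting out from 19: after the BBr3 treatment the crude product is peracetylated (Ac2O, pyridine, DMAP cat., rt) to 2-[4-(3,5-diacetoxy-4-bromophenoxy)-3,5-diacetoxyphenoxy]benzene-1,3,5-triyl triacetate F3. F3 is stable, can be chromatographed, and is separable from under-dealkylated acetates. Acid methanolysis (HCl in degassed MeOH, rt, argon) then releases target 20 without exposing phenoxides to base.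

**Further compounds**

F1 | step 6 | 2-[4-(4-bromo-3,5-dimethoxyphenoxy)-3,5-dimethoxyphenoxy]-1,3,5-trimethoxybenzene | COc1cc(OC)c(Oc2cc(OC)c(Oc3cc(OC)c(Br)c(OC)c3)c(OC)c2)c(OC)c1
F2 | step 2 | 2-bromo-5-iodo-1,3-dimethoxybenzene | COc1cc(I)cc(OC)c1Br
F3 | step 7 | 2-[4-(3,5-diacetoxy-4-bromophenoxy)-3,5-diacetoxyphenoxy]benzene-1,3,5-triyl triacetate | CC(=O)Oc1cc(OC(C)=O)c(Oc2cc(OC(C)=O)c(Oc3cc(OC(C)=O)c(Br)c(OC(C)=O)c3)c(OC(C)=O)c2)c(OC(C)=O)c1
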